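**Plan**

- Retrosynthesis: the C8 prenyl group is traced back to an allyl group (cross-metathesis) and the C4 ketone to a C4 alcohol. Ring C is then cut at O1–C2 and C3–C4 into a salicylaldehyde (ring A plus C4) and 4-methoxystyrene (ring B plus C2–C3).
- Forward: ring A is dressed first (ortho-demethylation, O-allylation, silylation, aromatic Claisen shift). Ring C is then closed onto it in one annulation that also brings in ring B. Oxidation, metathesis and desilylation finish the molecule.
- Enabling feature: in ring C the bonds O1–C2 and C3–C4 flank the C2–C3 unit. That unit is the vinyl group of 4-methoxystyrene, added across the C4=C4a–C8a=O1 oxa-diene latent in the ortho-hydroxybenzaldehyde.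
- Stereochemistry: C2 (S) is set in the annulation by a chiral BINOL-derived N-triflylphosphoramide. The C4 carbinol centre formed alongside is erased by oxidation, and no later step touches C2.

Key step: step 5

Assumption: the (R)-configured catalyst is taken to deliver the (2S) series; should the sense of induction prove opposite, the (S)-catalyst is used and nothing else changes.

**Route**

Step 1
Reactants: 1 2,4,6-trimethoxybenzaldehyde
Product: 3 2,6-dihydroxy-4-methoxybenzaldehyde, via 2-hydroxy-4,6-dimethoxybenzaldehyde 2 (not isolated)
Conditions: AlCl3 (4 equiv), CH2Cl2, 0 °C to reflux; then ice/aqueous HCl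
Reagents that add atoms: none
Why: Chelation-assisted Lewis-acid ether cleavage: AlCl3 held between the carbonyl oxygen and an ortho methoxy oxygen delivers chloride to that methyl group, so the two ortho ethers should fall in turn while the para ether, which cannot chelate, stays.

Step 2
Reactants: 3 2,6-dihydroxy-4-methoxybenzaldehyde; 4 allyl bromide
Product: 5 2-(allyloxy)-6-hydroxy-4-methoxybenzaldehyde
Conditions: K2CO3 (1.1 equiv), allyl bromide (1.05 equiv), acetone, 50 °C
Reagents that add atoms: none
Why: Williamson ether synthesis on a symmetric diol, so either hydroxyl gives the same product, and the remaining hydroxyl, locked in a hydrogen bond to the aldehyde, should be alkylated much more slowly.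

Step 3
Reactants: 5 2-(allyloxy)-6-hydroxy-4-methoxybenzaldehyde
Product: 6 2-(allyloxy)-6-(tert-butyldimethylsilyloxy)-4-methoxybenzaldehyde
Conditions: TBSCl, imidazole, DMF, rt
Reagents that add atoms: tert-butyldimethylsilyl chloride, CC(C)(C)[Si](C)(C)Cl
Why: Imidazole-promoted silylation of the only free phenol, which fixes without ambiguity which ortho oxygen stays capped in the annulation.

Step 4
Reactants: 6 2-(allyloxy)-6-(tert-butyldimethylsilyloxy)-4-methoxybenzaldehyde
Product: 8 3-allyl-6-(tert-butyldimethylsilyloxy)-2-hydroxy-4-methoxybenzaldehyde, via ortho-dienone 7 (not isolated)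
Conditions: 1,2-dichlorobenzene, 180 °C
Reagents that add atoms: none
Why: Aromatic Claisen rearrangement: the [3,3] shift can only reach the one unsubstituted ortho carbon (C3), and tautomerisation of the dienone releases the C2 phenol next to the new allyl group under neutral conditions that an aryl silyl ether should tolerate.

Step 5
Reactants: 8 3-allyl-6-(tert-butyldimethylsilyloxy)-2-hydroxy-4-methoxybenzaldehyde; 9 4-methoxystyrene
Product: 12 (2S,4S)-8-allyl-5-(tert-butyldimethylsilyloxy)-7-methoxy-2-(4-methoxyphenyl)chroman-4-ol, via oxocarbenium ion 10 (not isolated), via anisyl cation 11 (not isolated)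
Conditions: 9 (2 equiv, slow addition), (R)-3,3'-bis(2,4,6-triisopropylphenyl)-BINOL N-triflylphosphoramide (10 mol%), toluene, −40 °C; Et3N quench at −40 °C
Reagents that add atoms: none
Why: Proposed new method: the N-triflylphosphoramide protonates the aldehyde of 8 to the hydroxy-substituted ortho-quinone methide cation 10, the terminal carbon of 9 attacks its carbinyl carbon (C3–C4 bond) to give the 4-methoxybenzyl cation 11, and the free phenolic oxygen captures that cation (O1–C2 bond); the closest known reaction types are acid-promoted annulations of salicylaldehyde-derived alkoxy ortho-quinone methide cations with styrenes to 2-aryl-4-alkoxychromans and chiral N-triflylphosphoramide-catalysed [4+2] cycloadditions of ortho-quinone methides with styrenes. Ring C closes as a six-membered ring in a stepwise polar formal [4+2] mode, the last event being capture of the benzylic cation by oxygen through a chair-like transition state. C4 should be set in the C–C bond formation by the chiral anion, which is hydrogen-bonded to both the carbenium O–H and the phenol O–H and so shields one face of 10, and C2 should follow from closure inside the same contact ion pair with the anisyl group pseudo-equatorial, that is cis to the C4 hydroxyl. The step needs enantiofacial control at C2, closure through the C8a oxygen alone and an inert side-chain alkene: the first rests on the catalyst, the second on the silyl cap at the other ortho oxygen, and the third on carrying an allyl group, which is far less nucleophilic and far less easily protonated than a prenyl group. Low temperature and the cold amine quench are meant to keep the ionisable C4 alcohol of 12 and the excess styrene from reacting further, and the minor trans diastereomer is removed by chromatography before oxidation because it may carry the opposite configuration at C2.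

Step 6
Reactants: 12 (2S,4S)-8-allyl-5-(tert-butyldimethylsilyloxy)-7-methoxy-2-(4-methoxyphenyl)chroman-4-ol
Product: 13 (2S)-8-allyl-5-(tert-butyldimethylsilyloxy)-7-methoxy-2-(4-methoxyphenyl)chroman-4-one
Conditions: Dess–Martin periodinane, pyridine, CH2Cl2, 0 °C
Reagents that add atoms: none
Why: Dess–Martin oxidation of a secondary benzylic alcohol under pyridine-buffered conditions that should neither ionise C4 nor open the new ketone by retro-oxa-Michael reaction, so C2 is untouched and the C4 centre is removed.

Step 7
Reactants: 13 (2S)-8-allyl-5-(tert-butyldimethylsilyloxy)-7-methoxy-2-(4-methoxyphenyl)chroman-4-one; 14 2-methyl-2-butene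
Product: 15 (2S)-5-(tert-butyldimethylsilyloxy)-7-methoxy-2-(4-methoxyphenyl)-8-(3-methylbut-2-enyl)chroman-4-one
Conditions: second-generation Grubbs catalyst RuCl2(=CHPh)(PCy3)(H2IMes) (5 mol%), 2-methyl-2-butene/CH2Cl2, 40 °C, sealed vessel
Reagents that add atoms: none
Why: Olefin cross-metathesis of an allylarene with a large excess of a trisubstituted alkene, a standard way to turn aryl–allyl into aryl–prenyl with loss of propene, placed after the acid step so that the prenyl group never meets the Brønsted acid.

Step 8
Reactants: 15 (2S)-5-(tert-butyldimethylsilyloxy)-7-methoxy-2-(4-methoxyphenyl)-8-(3-methylbut-2-enyl)chroman-4-one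
Product: 16 flowerine, (2S)-5-hydroxy-7-methoxy-2-(4-methoxyphenyl)-8-(3-methylbut-2-enyl)chroman-4-one
Conditions: HF·pyridine, pyridine/THF, 0 °C
Reagents that add atoms: none
Why: Fluoride cleavage of an aryl silyl ether under buffered, mildly acidic conditions, which generate no phenoxide or enolate and so should leave the flavanone ring closed and C2 configurationally intact; the prenyl group has no free ortho phenol to cyclise onto.

**Compound list**

1 | 2,4,6-trimethoxybenzaldehyde | COc1cc(OC)c(C=O)c(OC)c1 | starting material
2 | 2-hydroxy-4,6-dimethoxybenzaldehyde (present in the flask as its aluminium chelate, not isolated) | COc1cc(O)c(C=O)c(OC)c1 | intermediate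
3 | 2,6-dihydroxy-4-methoxybenzaldehyde | COc1cc(O)c(C=O)c(O)c1 | intermediate
4 | allyl bromide | C=CCBr | starting material
5 | 2-(allyloxy)-6-hydroxy-4-methoxybenzaldehyde | C=CCOc1cc(OC)cc(O)c1C=O | intermediate
6 | 2-(allyloxy)-6-(tert-butyldimethylsilyloxy)-4-methoxybenzaldehyde | C=CCOc1cc(OC)cc(O[Si](C)(C)C(C)(C)C)c1C=O | intermediate
7 | 5-allyl-2-(tert-butyldimethylsilyloxy)-4-methoxy-6-oxocyclohexa-1,3-diene-1-carbaldehyde (racemic Claisen ortho-dienone, not isolated) | O=CC1=C(O[Si](C)(C)C(C)(C)C)C=C(OC)C(CC=C)C1=O | intermediate
8 | 3-allyl-6-(tert-butyldimethylsilyloxy)-2-hydroxy-4-methoxybenzaldehyde | O=Cc1c(O)c(CC=C)c(OC)cc1O[Si](C)(C)C(C)(C)C | intermediate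
9 | 4-methoxystyrene | C=Cc1ccc(OC)cc1 | starting material
10 | [3-allyl-6-(tert-butyldimethylsilyloxy)-2-hydroxy-4-methoxyphenyl](hydroxy)methylium (O-protonated 8, cation of the ion pair with the catalyst anion, not isolated) | [OH+]=Cc1c(O)c(CC=C)c(OC)cc1O[Si](C)(C)C(C)(C)C | intermediate
11 | (3S)-3-[3-allyl-6-(tert-butyldimethylsilyloxy)-2-hydroxy-4-methoxyphenyl]-3-hydroxy-1-(4-methoxyphenyl)propan-1-ylium (cation of the ion pair with the catalyst anion, not isolated) | COc1ccc([CH+]C[C@H](O)c2c(O)c(CC=C)c(OC)cc2O[Si](C)(C)C(C)(C)C)cc1 | intermediate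
12 | (2S,4S)-8-allyl-5-(tert-butyldimethylsilyloxy)-7-methoxy-2-(4-methoxyphenyl)chroman-4-ol (2,4-cis) | COc1ccc([C@@H]2C[C@H](O)c3c(O[Si](C)(C)C(C)(C)C)cc(OC)c(CC=C)c3O2)cc1 | intermediate
13 | (2S)-8-allyl-5-(tert-butyldimethylsilyloxy)-7-methoxy-2-(4-methoxyphenyl)chroman-4-one | COc1ccc([C@@H]2CC(=O)c3c(O[Si](C)(C)C(C)(C)C)cc(OC)c(CC=C)c3O2)cc1 | intermediate
14 | 2-methyl-2-butene | CC=C(C)C | starting material
15 | (2S)-5-(tert-butyldimethylsilyloxy)-7-methoxy-2-(4-methoxyphenyl)-8-(3-methylbut-2-enyl)chroman-4-one | COc1ccc([C@@H]2CC(=O)c3c(O[Si](C)(C)C(C)(C)C)cc(OC)c(CC=C(C)C)c3O2)cc1 | intermediate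
16 | flowerine, (2S)-5-hydroxy-7-methoxy-2-(4-methoxyphenyl)-8-(3-methylbut-2-enyl)chroman-4-one | COc1ccc([C@@H]2CC(=O)c3c(O)cc(OC)c(CC=C(C)C)c3O2)cc1 | target

**Step count**

Total steps: 8. Longest linear sequence: 8 steps (1 to 16); allyl bromide, 4-methoxystyrene and 2-methyl-2-butene enter as purchased reagents.

**Steps most likely to fail**

1. Step 5 (the annulation). What may go wrong: the benzylic cation may close outside the control of the chiral anion, giving poor enantiofacial selectivity at C2. The C4 alcohol of the product may re-ionise under the acid and eliminate or alkylate a second styrene. The 4-methoxystyrene may oligomerise cationically. The fallback uses known reactions only, sets out from 8 and comes back at 13. Addition of HC≡CMgBr (excess, THF, 0 °C) to the aldehyde should give the racemic propargylic alcohol 1-[3-allyl-6-(tert-butyldimethylsilyloxy)-2-hydroxy-4-methoxyphenyl]prop-2-yn-1-ol F1. MnO2 in CH2Cl2 should oxidise it to the ynone 1-[3-allyl-6-(tert-butyldimethylsilyloxy)-2-hydroxy-4-methoxyphenyl]prop-2-yn-1-one F2. K2CO3 in acetone should close this by 6-endo-dig oxa-Michael addition to the chromone 8-allyl-5-(tert-butyldimethylsilyloxy)-7-methoxy-4H-chromen-4-one F3. A rhodium-catalysed asymmetric 1,4-addition of 4-methoxyphenylboronic acid (Hayashi–Miyaura type) then sets C2 under ligand control and gives 13 directly. Its conditions are [RhCl(C2H4)2]2, a chiral 2,5-diphenylbicyclo[2.2.2]octa-2,5-diene ligand of the antipode that delivers the 2S series, aqueous K3PO4 and toluene.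

2. Step 4 (Claisen rearrangement). What may go wrong: at 180 °C the silyl group may be transferred to the newly released phenol or lost, and some allyl may drift on to the para carbon. The fallback sets out from 5 and comes back at 8. The free phenol 5 is rearranged first (1,2-dichlorobenzene, 180 °C) to 3-allyl-2,6-dihydroxy-4-methoxybenzaldehyde F4, so that no silyl ether is exposed to heat. TBSCl (1 equiv), imidazole, CH2Cl2, 0 °C should then silylate the C6 hydroxyl, whose outer neighbour is a hydrogen, in preference to the C2 hydroxyl wedged between the allyl and formyl groups, giving 8.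

3. Step 6 (oxidation). What may go wrong: the trioxygenated benzylic alcohol may ionise and eliminate under the acetic acid released by the oxidant, or oxidation may be slow next to the bulky peri silyl ether. The fallback sets out from 12 and comes back at 16, with deprotection moved ahead of oxidation. Bu4NF buffered with AcOH in THF at 0 °C should give the diol (2S,4S)-8-allyl-7-methoxy-2-(4-methoxyphenyl)chroman-4,5-diol F5. MnO2 in CH2Cl2, a neutral heterogeneous oxidant for benzylic alcohols, should take it to (2S)-8-allyl-5-hydroxy-7-methoxy-2-(4-methoxyphenyl)chroman-4-one F6, whose C5 hydroxyl is tied up in a hydrogen bond to the new ketone. Cross-metathesis of this ketone with 14 under the conditions of step 7 then gives 16.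

Further compounds
F1 | step 5 | 1-[3-allyl-6-(tert-butyldimethylsilyloxy)-2-hydroxy-4-methoxyphenyl]prop-2-yn-1-ol (racemic) | C#CC(O)c1c(O)c(CC=C)c(OC)cc1O[Si](C)(C)C(C)(C)C
F2 | step 5 | 1-[3-allyl-6-(tert-butyldimethylsilyloxy)-2-hydroxy-4-methoxyphenyl]prop-2-yn-1-one | C#CC(=O)c1c(O)c(CC=C)c(OC)cc1O[Si](C)(C)C(C)(C)C
F3 | step 5 | 8-allyl-5-(tert-butyldimethylsilyloxy)-7-methoxy-4H-chromen-4-one | C=CCc1c(OC)cc(O[Si](C)(C)C(C)(C)C)c2c(=O)ccoc12
F4 | step 4 | 3-allyl-2,6-dihydroxy-4-methoxybenzaldehyde | C=CCc1c(O)c(C=O)c(O)cc1OC
F5 | step 6 | (2S,4S)-8-allyl-7-methoxy-2-(4-methoxyphenyl)chroman-4,5-diol | COc1ccc([C@@H]2C[C@H](O)c3c(O)cc(OC)c(CC=C)c3O2)cc1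
F6 | step 6 | (2S)-8-allyl-5-hydroxy-7-methoxy-2-(4-methoxyphenyl)chroman-4-one | COc1ccc([C@@H]2CC(=O)c3c(O)cc(OC)c(CC=C)c3O2)cc1
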